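Ring B (C5–C10, eudesmane numbering) is closed last, at C7–C8, by an indium-mediated intramolecular Barbier allylation. The step exploits the array C8(OH)–C7H–C11(=C13H2)–CO2Me: a 2-(methoxycarbonyl)allylindium attacks a pendant aldehyde through C7, so one operation creates ring B, the C7 and C8 stereocentres and the α-methylene ester. The step is convergent, since C7-epimeric bromides funnel through one fluxional allylindium, and the axial C10 methyl should enforce the all-equatorial ring. The precursor is a monocyclic cyclohexanone (ring A) carrying an acetaldehyde arm on C10 and a bromoallyl arm on C5, built by indium γ-bromoallylation of a stereolabile 2-formyl ketone.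

Key step: step 11

Remark: ring carbons carry eudesmane numbers throughout (ring A = C1–C5 and C10; ring B = C5–C10; C11–C13 = acrylate carbons on C7). The target is the (1R,5S,6S,7S,8S,10R) isomer encoded in the SMILES. C7 of compounds 12–14 is an epimeric mixture, which is erased in step 11.

Step 1
Reactants: 1 2-methylcyclohex-2-en-1-one
Product: 2 (R)-2-methylcyclohex-2-en-1-ol
Conditions: (S)-Me-CBS oxazaborolidine (10 mol %), catecholborane, toluene, −78 °C; aq. NaOH work-up
Reagents that add atoms: none
Why: Corey–Bakshi–Shibata reduction, in which the α-branched alkenyl flank acts as the large group, so the (S)-catalyst should deliver hydride to the face that gives the (R)-allylic alcohol (later C1).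

Step 2
Reactants: 2 (R)-2-methylcyclohex-2-en-1-ol
Product: 3 (R)-tert-butyldimethyl[(2-methylcyclohex-2-en-1-yl)oxy]silane
Conditions: TBSCl, imidazole, DMF, rt
Reagents that add atoms: tert-butyldimethylsilyl chloride, CC(C)(C)[Si](C)(C)Cl
Why: Standard silylation of a secondary allylic alcohol; the bulky ether later directs the conjugate addition and survives to the last step.

Step 3
Reactants: 3 (R)-tert-butyldimethyl[(2-methylcyclohex-2-en-1-yl)oxy]silane
Product: 4 (R)-4-(tert-butyldimethylsilyloxy)-3-methylcyclohex-2-en-1-one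
Conditions: Rh2(cap)4 (1 mol %), t-BuOOH (70% aq.), K2CO3, CH2Cl2, rt
Reagents that add atoms: tert-butyl hydroperoxide, CC(C)(C)OO
Why: Dirhodium-catalysed allylic C–H oxidation should attack the ring CH2 next to the less substituted alkene carbon and give the enone without touching the silyloxy stereocentre.

Step 4
Reactants: 4 (R)-4-(tert-butyldimethylsilyloxy)-3-methylcyclohex-2-en-1-one
Product: 5 {[(3R,4R)-3-allyl-4-(tert-butyldimethylsilyloxy)-3-methylcyclohex-1-en-1-yl]oxy}trimethylsilane
Conditions: allylMgBr, CuBr·SMe2, LiCl, TMSCl, THF, −78 °C; cold NaHCO3/pentane work-up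
Reagents that add atoms: allylmagnesium bromide, C=CC[Mg]Br; chlorotrimethylsilane, C[Si](C)(C)Cl
Why: TMSCl-accelerated conjugate addition of allylcopper should create the quaternary C10 by axial attack anti to the γ-silyloxy group (allyl trans to OTBS, methyl cis), and the enolate is trapped regiospecifically as the C4–C5 silyl enol ether.

Step 5
Reactants: 5 {[(3R,4R)-3-allyl-4-(tert-butyldimethylsilyloxy)-3-methylcyclohex-1-en-1-yl]oxy}trimethylsilane
Product: 7 (3R,4R,Z)-3-allyl-4-(tert-butyldimethylsilyloxy)-2-(hydroxymethylene)-3-methylcyclohexan-1-one, via lithium enolate 6 (not isolated)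
Conditions: MeLi, THF, 0 °C; then HCO2CH2CF3, −78 → 0 °C; 1 M HCl work-up
Reagents that add atoms: 2,2,2-trifluoroethyl formate, O=COCC(F)(F)F
Why: Methyllithium unmasks the regiodefined lithium enolate, which should undergo crossed Claisen C-formylation at C5 with the activated formate; the product is the chelated enol of the 2-formyl ketone, so C5 stays stereolabile.

Step 6
Reactants: 8 methyl 2-(bromomethyl)acrylate
Product: 9 methyl 2,3-dibromo-2-(bromomethyl)propanoate
Conditions: Br2, CH2Cl2, 0 °C → rt
Reagents that add atoms: bromine, BrBr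
Why: Electrophilic addition of bromine across the acrylate double bond should give the tribromide; no stereocentre is formed because the two CH2Br groups are identical.

Step 7
Reactants: 9 methyl 2,3-dibromo-2-(bromomethyl)propanoate
Product: 10 methyl (Z)-3-bromo-2-(bromomethyl)acrylate
Conditions: Et3N (1.05 equiv), Et2O, 0 °C
Reagents that add atoms: none
Why: E2 dehydrobromination (proton from a CH2Br group, tertiary α-bromide as leaving group) should give the conjugated vinyl bromide with bromine trans to the ester; the alkene geometry is lost in step 8.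

Step 8
Reactants: 7 (3R,4R,Z)-3-allyl-4-(tert-butyldimethylsilyloxy)-2-(hydroxymethylene)-3-methylcyclohexan-1-one; 10 methyl (Z)-3-bromo-2-(bromomethyl)acrylate
Product: 12 methyl (3RS,4R)-4-[(1S,2R,3R)-2-allyl-3-(tert-butyldimethylsilyloxy)-2-methyl-6-oxocyclohexyl]-3-bromo-4-hydroxy-2-methylidenebutanoate, via allylindium 11 (not isolated)
Conditions: In powder (1.5 equiv), 10 (3 equiv), THF/H2O 1:1, rt, sonication
Reagents that add atoms: none
Why: Barbier-type γ-haloallylation in water, in which indium inserts into the allylic C–Br bond and the γ-bromoallylindium adds through its CHBr carbon to the formyl group of the keto-aldehyde tautomer (indium allylations tolerate enolised 1,3-dicarbonyls); the enol equilibrates C5, the reacting tautomer should carry the formyl group equatorial (trans to the C10 allyl arm), and chelation or Felkin–Anh attack anti to C10 should set the 5,6-anti relationship.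

Step 9
Reactants: 12 methyl (3RS,4R)-4-[(1S,2R,3R)-2-allyl-3-(tert-butyldimethylsilyloxy)-2-methyl-6-oxocyclohexyl]-3-bromo-4-hydroxy-2-methylidenebutanoate
Product: 13 methyl (3RS,4R)-4-[(1S,2R,3R)-2-allyl-3-(tert-butyldimethylsilyloxy)-2-methyl-6-oxocyclohexyl]-3-bromo-2-methylidene-4-(triethylsilyloxy)butanoate
Conditions: TESOTf, 2,6-lutidine, CH2Cl2, −78 °C
Reagents that add atoms: triethylsilyl trifluoromethanesulfonate, CC[Si](CC)(CC)OS(=O)(=O)C(F)(F)F
Why: Low-temperature silyl triflate silylation protects the hindered C6 hydroxyl before it can lactonise or eliminate and marks O6, so that only O8 is free after ring closure; the hindered base should spare the allylic bromide.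

Step 10
Reactants: 13 methyl (3RS,4R)-4-[(1S,2R,3R)-2-allyl-3-(tert-butyldimethylsilyloxy)-2-methyl-6-oxocyclohexyl]-3-bromo-2-methylidene-4-(triethylsilyloxy)butanoate
Product: 14 methyl (3RS,4R)-3-bromo-4-[(1S,2R,3R)-3-(tert-butyldimethylsilyloxy)-2-methyl-6-oxo-2-(2-oxoethyl)cyclohexyl]-2-methylidene-4-(triethylsilyloxy)butanoate
Conditions: O3, acetone/H2O 95:5, 0 °C, Sudan III end-point
Reagents that add atoms: ozone, [O-][O+]=O
Why: Ozonolysis in aqueous acetone, where ozone should cleave the electron-rich monosubstituted alkene much faster than the electron-poor acrylate, and water traps the carbonyl oxide so the aldehyde forms without a nucleophilic reductant that would attack the allylic bromide.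

Step 11
Reactants: 14 methyl (3RS,4R)-3-bromo-4-[(1S,2R,3R)-3-(tert-butyldimethylsilyloxy)-2-methyl-6-oxo-2-(2-oxoethyl)cyclohexyl]-2-methylidene-4-(triethylsilyloxy)butanoate
Product: 16 methyl 1β-(tert-butyldimethylsilyloxy)-8α-hydroxy-4-oxo-6α-(triethylsilyloxy)-15-nor-5αH,7αH-eudesm-11(13)-en-12-oate, via allylindium 15 (not isolated)
Conditions: In powder (2 equiv), THF/H2O 3:1 (0.01 M), rt; pH 7 work-up
Reagents that add atoms: none
Why: Indium inserts into the allylic C–Br bond and the fluxional 2-(methoxycarbonyl)allylindium (metal on C13) adds through its γ-carbon C7 to the C8 aldehyde; the closest known reaction type is the indium- or chromium-mediated cyclisation of ω-formyl 2-(bromomethyl)alk-2-enoates used for α-methylene lactone terpenoids. Ring B (C5–C10) closes in a 6-exo-trig mode at the carbonyl with SE2′ transposition of the allyl unit, which regenerates the C11=C13 methylene ester. C7 should be set by a chair-like ring-B transition state, templated by the fixed C5, C6 and C10 centres, that places the acrylate equatorial and trans to the C6 silyloxy group. C8 should be set by the trans-fused Zimmerman–Traxler chair with the metal-bound oxygen equatorial, because the alternative places that oxygen axial and syn to the axial C10 methyl. The step needs γ- over α-attack, secured because α-attack would give an eight-membered ring, and needs convergence of the C7-epimeric (or SN2′-isomerised) bromides, secured because all give the same allylindium by 1,3-metal shift. The C4 ketone is a poorer electrophile and cannot be reached by C7 in a normal ring, and water-tolerant indium should leave the silyl ethers and the ester intact.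

Step 12
Reactants: 17 methyl 2-(hydroxymethyl)acrylate
Product: 18 methyl 2-[(tert-butyldimethylsilyloxy)methyl]acrylate
Conditions: TBSCl, imidazole, CH2Cl2, 0 °C → rt
Reagents that add atoms: tert-butyldimethylsilyl chloride, CC(C)(C)[Si](C)(C)Cl
Why: Standard silylation of a primary allylic alcohol, which prevents self-esterification of the acid made in step 13.

Step 13
Reactants: 18 methyl 2-[(tert-butyldimethylsilyloxy)methyl]acrylate
Product: 19 2-[(tert-butyldimethylsilyloxy)methyl]acrylic acid
Conditions: LiOH·H2O, THF/H2O, 0 °C; 1 M HCl to pH 4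
Reagents that add atoms: lithium hydroxide, [Li+].[OH-]
Why: Saponification of the methyl ester at 0 °C, conditions under which the primary TBS ether should be stable.

Step 14
Reactants: 16 methyl 1β-(tert-butyldimethylsilyloxy)-8α-hydroxy-4-oxo-6α-(triethylsilyloxy)-15-nor-5αH,7αH-eudesm-11(13)-en-12-oate; 19 2-[(tert-butyldimethylsilyloxy)methyl]acrylic acid
Product: 20 methyl 1β-(tert-butyldimethylsilyloxy)-8α-{2-[(tert-butyldimethylsilyloxy)methyl]acryloyloxy}-4-oxo-6α-(triethylsilyloxy)-15-nor-5αH,7αH-eudesm-11(13)-en-12-oate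
Conditions: DCC, DMAP (0.2 equiv), CH2Cl2, 0 °C → rt
Reagents that add atoms: none
Why: Steglich esterification of the equatorial C8 alcohol with retention at C8; O6 and O1 are silylated, so no regiochemical question arises.

Step 15
Reactants: 20 methyl 1β-(tert-butyldimethylsilyloxy)-8α-{2-[(tert-butyldimethylsilyloxy)methyl]acryloyloxy}-4-oxo-6α-(triethylsilyloxy)-15-nor-5αH,7αH-eudesm-11(13)-en-12-oate
Product: 21 methyl 1β,6α-dihydroxy-8α-[2-(hydroxymethyl)acryloyloxy]-4-oxo-15-nor-5αH,7αH-eudesm-11(13)-en-12-oate (CNP0144895.1)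
Conditions: HF·pyridine, pyridine, THF, 0 °C → rt
Reagents that add atoms: none
Why: Buffered fluoride desilylation should cleave the three silyl ethers without touching the β-hydroxy ketone, the two esters or the acrylate units, and no stereocentre is affected.

Compound list
1 | 2-methylcyclohex-2-en-1-one | CC1=CCCCC1=O | starting material
2 | (R)-2-methylcyclohex-2-en-1-ol | CC1=CCCC[C@H]1O | intermediate
3 | (R)-tert-butyldimethyl[(2-methylcyclohex-2-en-1-yl)oxy]silane | CC1=CCCC[C@H]1O[Si](C)(C)C(C)(C)C | intermediate
4 | (R)-4-(tert-butyldimethylsilyloxy)-3-methylcyclohex-2-en-1-one | CC1=CC(=O)CC[C@H]1O[Si](C)(C)C(C)(C)C | intermediate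
5 | {[(3R,4R)-3-allyl-4-(tert-butyldimethylsilyloxy)-3-methylcyclohex-1-en-1-yl]oxy}trimethylsilane (allyl trans to OTBS) | C=CC[C@@]1(C)[C@H](O[Si](C)(C)C(C)(C)C)CCC(O[Si](C)(C)C)=C1 | intermediate
6 | lithium (3R,4R)-3-allyl-4-(tert-butyldimethylsilyloxy)-3-methylcyclohex-1-en-1-olate | C=CC[C@@]1(C)[C@H](O[Si](C)(C)C(C)(C)C)CCC(O[Li])=C1 | intermediate (not isolated)
7 | (3R,4R,Z)-3-allyl-4-(tert-butyldimethylsilyloxy)-2-(hydroxymethylene)-3-methylcyclohexan-1-one (enol of the 2-formyl ketone) | C=CC[C@@]1(C)[C@H](O[Si](C)(C)C(C)(C)C)CCC(=O)/C1=C\O | intermediate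
8 | methyl 2-(bromomethyl)acrylate | C=C(CBr)C(=O)OC | starting material
9 | methyl 2,3-dibromo-2-(bromomethyl)propanoate | BrCC(Br)(CBr)C(=O)OC | intermediate
10 | methyl (Z)-3-bromo-2-(bromomethyl)acrylate | Br/C=C(\CBr)C(=O)OC | intermediate
11 | [3-bromo-2-(methoxycarbonyl)allyl]indium dibromide (fluxional) | COC(=O)C(C[In](Br)Br)=CBr | intermediate (not isolated)
12 | methyl (3RS,4R)-4-[(1S,2R,3R)-2-allyl-3-(tert-butyldimethylsilyloxy)-2-methyl-6-oxocyclohexyl]-3-bromo-4-hydroxy-2-methylidenebutanoate | C=CC[C@@]1(C)[C@H](O[Si](C)(C)C(C)(C)C)CCC(=O)[C@@H]1[C@@H](O)C(Br)C(=C)C(=O)OC | intermediate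
13 | methyl (3RS,4R)-4-[(1S,2R,3R)-2-allyl-3-(tert-butyldimethylsilyloxy)-2-methyl-6-oxocyclohexyl]-3-bromo-2-methylidene-4-(triethylsilyloxy)butanoate | C=CC[C@@]1(C)[C@H](O[Si](C)(C)C(C)(C)C)CCC(=O)[C@@H]1[C@@H](O[Si](CC)(CC)CC)C(Br)C(=C)C(=O)OC | intermediate
14 | methyl (3RS,4R)-3-bromo-4-[(1S,2R,3R)-3-(tert-butyldimethylsilyloxy)-2-methyl-6-oxo-2-(2-oxoethyl)cyclohexyl]-2-methylidene-4-(triethylsilyloxy)butanoate | O=CC[C@@]1(C)[C@H](O[Si](C)(C)C(C)(C)C)CCC(=O)[C@@H]1[C@@H](O[Si](CC)(CC)CC)C(Br)C(=C)C(=O)OC | intermediate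
15 | allylindium dibromide derived from 14 (indium on C13, C7=C11 double bond, geometry fluxional) | O=CC[C@@]1(C)[C@H](O[Si](C)(C)C(C)(C)C)CCC(=O)[C@@H]1[C@@H](O[Si](CC)(CC)CC)C=C(C[In](Br)Br)C(=O)OC | intermediate (not isolated)
16 | methyl 1β-(tert-butyldimethylsilyloxy)-8α-hydroxy-4-oxo-6α-(triethylsilyloxy)-15-nor-5αH,7αH-eudesm-11(13)-en-12-oate (trans-decalin, 10β-methyl) | O[C@H]1C[C@@]2(C)[C@H](O[Si](C)(C)C(C)(C)C)CCC(=O)[C@@H]2[C@@H](O[Si](CC)(CC)CC)[C@@H]1C(=C)C(=O)OC | intermediate
17 | methyl 2-(hydroxymethyl)acrylate | C=C(CO)C(=O)OC | starting material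
18 | methyl 2-[(tert-butyldimethylsilyloxy)methyl]acrylate | C=C(CO[Si](C)(C)C(C)(C)C)C(=O)OC | intermediate
19 | 2-[(tert-butyldimethylsilyloxy)methyl]acrylic acid | C=C(CO[Si](C)(C)C(C)(C)C)C(=O)O | intermediate
20 | methyl 1β-(tert-butyldimethylsilyloxy)-8α-{2-[(tert-butyldimethylsilyloxy)methyl]acryloyloxy}-4-oxo-6α-(triethylsilyloxy)-15-nor-5αH,7αH-eudesm-11(13)-en-12-oate | C=C(CO[Si](C)(C)C(C)(C)C)C(=O)O[C@H]1C[C@@]2(C)[C@H](O[Si](C)(C)C(C)(C)C)CCC(=O)[C@@H]2[C@@H](O[Si](CC)(CC)CC)[C@@H]1C(=C)C(=O)OC | intermediate
21 | methyl 1β,6α-dihydroxy-8α-[2-(hydroxymethyl)acryloyloxy]-4-oxo-15-nor-5αH,7αH-eudesm-11(13)-en-12-oate, (1R,5S,6S,7S,8S,10R) | C=C(CO)C(=O)O[C@H]1C[C@@]2(C)[C@H](O)CCC(=O)[C@@H]2[C@@H](O)[C@@H]1C(=C)C(=O)OC | target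

Total step count: 15
Longest linear sequence: 11 steps (steps 1–5, 8–11, 14, 15)

Steps most likely to fail

1. Step 8. The acidic enol of 7 may protonate the allylindium faster than its aldehyde tautomer is allylated. The product, itself an activated allylic bromide, may undergo a second indium insertion (reduction or diene formation) or lactonise. The tautomer with an axial formyl group may react and erode the C5/C6 control. The fallback sets out from 5 and comes back at 16. The lithium enolate of 5 (MeLi, THF) would be treated with 3-methylbut-2-enal to give the 5,6-anti aldol adduct F1 (Zimmerman–Traxler; the facial sense at C5 would have to be confirmed). Silylation with TESOTf/2,6-lutidine would give the silyl ether F2. Indicator-controlled ozonolysis of the more electron-rich trisubstituted alkene (PPh3 work-up) would give the α-silyloxy aldehyde F3. A Morita–Baylis–Hillman reaction with methyl acrylate and DABCO would give the allylic alcohol F4. NBS/Me2S would convert it with SN2′ transposition into the (Z)-2-(bromomethyl)enoate F5. Ozonolysis of the allyl arm as in step 10 would give the aldehyde F6. Under the conditions of step 11, F6 would form the same allylindium 15 and close to 16.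

2. Step 11. The cis-fused transition state of the Z-configured allylindium may compete and give the axial C8 alcohol, which tends to lactonise onto the ester; the allylindium may also be protonated before it cyclises. The fallback sets out from 14 and comes back at 20. If the 8β-alcohol F7 predominates, it would be isolated after a buffered work-up and esterified with acid 19 under Mitsunobu conditions (PPh3, DIAD, toluene, 0 °C). The SN2 inversion at C8 would then deliver 20 directly, so step 14 is replaced and not repeated.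

3. Step 5. The hindered enolate next to the quaternary C10 may be O-formylated, or may exchange protons with the product so that regiochemical integrity is lost and formylation occurs at C3. The fallback sets out from 5 and comes back at 7. A Mukaiyama-type reaction of the silyl enol ether 5 with trimethyl orthoformate (BF3·OEt2, CH2Cl2, −78 °C) would give the β-keto dimethyl acetal F8 regiospecifically. Mild aqueous acid (TFA/H2O/CHCl3, 0 °C) would then unmask the 2-formyl ketone 7.

Further compounds
F1 | step 8 | 5,6-anti aldol adduct of the ring-A ketone with 3-methylbut-2-enal (free C6 hydroxyl, C7=C(CH3)2, configuration as in 12) | C=CC[C@@]1(C)[C@H](O[Si](C)(C)C(C)(C)C)CCC(=O)[C@@H]1[C@@H](O)C=C(C)C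
F2 | step 8 | 6-O-triethylsilyl ether of F1 | C=CC[C@@]1(C)[C@H](O[Si](C)(C)C(C)(C)C)CCC(=O)[C@@H]1[C@@H](O[Si](CC)(CC)CC)C=C(C)C
F3 | step 8 | α-(triethylsilyloxy) aldehyde (C7 aldehyde, allyl arm intact) | C=CC[C@@]1(C)[C@H](O[Si](C)(C)C(C)(C)C)CCC(=O)[C@@H]1[C@@H](O[Si](CC)(CC)CC)C=O
F4 | step 8 | Morita–Baylis–Hillman alcohol (C7 hydroxyl, epimeric mixture; methyl 2-methylidene ester) | C=CC[C@@]1(C)[C@H](O[Si](C)(C)C(C)(C)C)CCC(=O)[C@@H]1[C@@H](O[Si](CC)(CC)CC)C(O)C(=C)C(=O)OC
F5 | step 8 | (Z)-2-(bromomethyl)enoate (primary allylic bromide, C7=C11) | C=CC[C@@]1(C)[C@H](O[Si](C)(C)C(C)(C)C)CCC(=O)[C@@H]1[C@@H](O[Si](CC)(CC)CC)/C=C(\CBr)C(=O)OC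
F6 | step 8 | C8 aldehyde of F5 (allylic isomer of 14) | O=CC[C@@]1(C)[C@H](O[Si](C)(C)C(C)(C)C)CCC(=O)[C@@H]1[C@@H](O[Si](CC)(CC)CC)/C=C(\CBr)C(=O)OC
F7 | step 11 | 8-epimer of 16 (8β-hydroxy, axial) | O[C@@H]1C[C@@]2(C)[C@H](O[Si](C)(C)C(C)(C)C)CCC(=O)[C@@H]2[C@@H](O[Si](CC)(CC)CC)[C@@H]1C(=C)C(=O)OC
F8 | step 5 | (3R,4R)-3-allyl-4-(tert-butyldimethylsilyloxy)-2-(dimethoxymethyl)-3-methylcyclohexan-1-one (C2 epimers) | C=CC[C@@]1(C)[C@H](O[Si](C)(C)C(C)(C)C)CCC(=O)C1C(OC)OC
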